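## The problem

The target 17 is a flavan: a chroman that carries a 3,5-dimethoxyphenyl group (ring B) at C2 and whose benzo ring (ring A) is a phloroglucinol. Ring A has free hydroxyls at C5 and C7, a prenyl group at C6 between them, hydrogen at C8, and its third oxygen built into the pyran ring as O1. C2 (R) is the only stereocentre; it is a benzylic ether carbon with no neighbour to relay from, so it must be set by a reagent and then kept away from conditions that ionise or hydrogenolyse the C2–O1 bond. The second demand is regiochemical: in any route that starts from a phloroglucinol, the oxygen that becomes O1 must be told apart from the one at C5, and a mistake gives the 8-prenyl isomer. The prenyl alkene between two phenols rules out catalytic hydrogenation and strong acid (cyclisation to a 2,2-dimethylchroman, addition of HX). The ring A hydroxyls must end free beside two ring B methyl ethers, which excludes a global dealkylation. The feature that opens a short route is the carbonyl pattern hidden in ring A: C5(OH)–C6(prenyl)–C7(OH) is a 2-prenylmalonyl unit, and C8–C8a(O1)–C4a is the enol ether of a methyl ketone whose oxygen and α-methylene are already tied into the pyran ring. Two nucleophilic α-carbons and two acyl carbons therefore add up to the aromatic ring without any redox change, with O1 in place before ring A exists and the prenyl position fixed by connectivity.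

## Retrosynthesis

**Cut 1, C7–C8 and C4a–C5 (17 ⇒ 8 + 13).** Ring A is opened at the two bonds that join the malonyl carbons to the α-carbons of the enol ether, giving the exocyclic enol ether 8 and 2-prenylmalonyl dichloride 13. The forward reaction passes through the mono-acylated enone 14, the acylketene 15 and the non-aromatic diketone 16. Cuts inside the pyran ring would keep ring A as a bought phloroglucinol and bring oxygen differentiation, prenyl placement and protecting groups with them. This cut needs none of these, divides the molecule into two halves of similar size and creates no stereocentre. It asks the forward step for two C-acylations and an aromatisation under conditions mild enough for an enol ether, a prenyl alkene and a benzylic ether.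

**Cut 2, the exocyclic C=CH2 (8 ⇒ 7).** The methylene carbon (future C8) is removed to leave lactone 7. A titanium-mediated carbonyl methylenation is the only operation required, and it is neither acidic nor basic at the benzylic carbon. The endocyclic double-bond isomer of 8 would serve equally well, because the annulation acylates both α-carbons in either order.

**Cut 3, the lactone C–O acyl bond and the C2–H bond (7 ⇒ 6 ⇒ 5).** Opening the lactone gives hydroxy ester 6, and removal of the carbinol hydrogen gives aryl keto ester 5. An aryl alkyl ketone is the ideal substrate for ruthenium-catalysed asymmetric transfer hydrogenation, so the single stereocentre is set early and on a simple compound. Lactonisation is an acyl substitution and cannot invert it.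

**Cut 4, the aryl–carbonyl bond (5 ⇒ 4 ⇒ 1 + 2).** Ester 5 comes from acid 4, which is cut between ring B and the ketone carbon into bromide 1 (as its Grignard reagent 3) and glutaric anhydride 2. Electrophilic acylation of a dimethoxyarene would go ortho/para to the methoxy groups, so the meta,meta pattern has to come from the halide. The anhydride supplies in one piece all five carbons that become C2, C3, C4, C4a and C8a.

**Cut 5, the malonyl branch (13 ⇒ 12 ⇒ 11 ⇒ 9 + 10).** The dichloride 13 is the acid chloride of diacid 12, which comes from diester 11 by saponification; 11 is cut at the allylic C–C bond into diethyl malonate 9 and prenyl bromide 10. This is the classical malonic ester sequence, and its only special demand is gentle handling of the prenyl alkene at the acid chloride stage.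

## Roads not taken

**Alternative 1: ring A by diene cycloaddition onto a chiral dihydropyranone.**
- Cut: C8–C8a and C4a–C5, so ring A is again made de novo, but at the flavanone oxidation level.
- Forward step: the sulfinyl dihydropyranone A2 takes up the 1-methoxy-1,3-bis(silyloxy)diene A3 across its sulfinyl-bearing alkene; loss of PhSOH and methanol aromatises the adduct to flavanone A1.
- Merits: the pyranone core is accessible by a catalytic asymmetric hetero-Diels–Alder reaction. Cycloaddition followed by aromatising elimination is a better-charted ring-forming event than a double acylation. The polarity of diene and enone places prenyl at C6.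
- Weak points: A1 carries a C4 carbonyl that the target lacks. Removing it costs two or three redox steps in the presence of the prenyl alkene, free phenols and the benzylic ether. A 5-hydroxyflavanone can also open to the chalcone under base and lose its C2 configuration. The fully substituted diene terminus of A3 must bond to the sulfinyl-bearing carbon of A2, a congested union, and the sulfoxide costs two further steps.
- Comparison: this road is ahead in precedent for the key event. The chosen plan sets against it direct arrival at the flavan oxidation level, no epimerisable intermediate and a shorter sequence.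

**Alternative 2: ring-closing metathesis of a chiral aryl allyl ether.**
- Cut: C3=C4, preceded by an iridium-catalysed allylic etherification ([Ir(cod)Cl]2 with a chiral phosphoramidite) that makes O1–C2 and sets C2.
- Forward step: the second-generation Grubbs catalyst, RuCl2(=CHPh)(PCy3)(H2IMes), closes diene ether A5 to the 2H-chromene A4; alkene saturation and MOM removal follow.
- Merits: every step has close precedent, and C2 is set by catalyst control. On certainty of the individual steps this road is clearly better than the chosen plan.
- Weak points: ring A must be carved out of phloroglucinol with its oxygens differentiated, prenyl placed and two MOM groups put on and taken off. The prenyl alkene is a second metathesis partner. The C3=C4 bond of A4 must be reduced beside the prenyl alkene and a C2–O bond that is both allylic and benzylic. 2-Aryl-2H-chromenes can open reversibly to dienones, which would erode C2. The final acid step acts next to the prenyl group.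
- Comparison: roughly twelve steps with protecting groups and a delicate chemoselective reduction, against eight steps without protecting groups. The chosen plan pays for this with one unprecedented step.

**Alternative 3: asymmetric ortho-quinone methide/styrene hetero-Diels–Alder.**
- Cut: C3–C4 and O1–C2 in one [4+2].
- Forward step: a BINOL-derived chiral phosphoric acid dehydrates salicyl alcohol A7 to the ortho-quinone methide, which adds 3,5-dimethoxystyrene A8 to give the bis-MOM flavan A6; acid then frees the phenols.
- Merits: the most convergent road. The pyran ring and the stereocentre form together, the phloroglucinol-type quinone methide forms easily, and only one step follows. The regiochemistry is safe if A7 is made from a symmetric 4-prenylphenol.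
- Weak points: the quinone methide has an unsubstituted methide carbon, and the stereocentre arises at the styrene carbon, remote from the catalyst-bound oxygen, so high selectivity is not assured. A8 has no para donor and is a modest dienophile, while its ring carbons next to the methoxy groups can be alkylated by the quinone methide. MOM acetals and the prenyl group must survive the Brønsted acid.
- Comparison: in step count this road is about level with the chosen plan once the synthesis of A7 is counted, and its reaction type is established. The chosen plan sets against it that C2 comes from an aryl ketone transfer hydrogenation, a most dependable asymmetric reaction, and that the uncertain step creates no stereocentre.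

Key step: step 8

## Route

Assumption: the aryl-bearing carbon keeps the descriptor R from 6 to 17, because no bond to it is made or broken after step 3 and its substituent ranking (O > aryl > CH2 > H) does not change.

Step 1
Reactants: 1 1-bromo-3,5-dimethoxybenzene; 2 glutaric anhydride
Product: 4 5-(3,5-dimethoxyphenyl)-5-oxopentanoic acid, via arylmagnesium bromide 3 (not isolated)
Conditions: Mg, I2 (cat.), THF, 40 °C; solution of 3 added to 2 (1.2 equiv), THF, −78 → 0 °C; aq. HCl
Reagents that add atoms: none
Why: Grignard formation and ring-opening acylation of a cyclic anhydride; inverse addition at low temperature and the magnesium carboxylate formed on opening hold the reaction at the ketone stage, and the bromide supplies the meta,meta pattern that electrophilic acylation cannot give.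

Step 2
Reactants: 4 5-(3,5-dimethoxyphenyl)-5-oxopentanoic acid
Product: 5 methyl 5-(3,5-dimethoxyphenyl)-5-oxopentanoate
Conditions: MeOH, H2SO4 (cat.), reflux
Reagents that add atoms: methanol, CO
Why: Fischer esterification; the ester keeps a free acid away from the transfer hydrogenation and provides the leaving group for the later lactonisation.

Step 3
Reactants: 5 methyl 5-(3,5-dimethoxyphenyl)-5-oxopentanoate
Product: 7 (R)-6-(3,5-dimethoxyphenyl)tetrahydro-2H-pyran-2-one, via hydroxy ester 6 (not isolated)
Conditions: RuCl(p-cymene)[(R,R)-TsDPEN] (1 mol %), HCO2H/Et3N (5:2), 30 °C; then TsOH·H2O (cat.), CH2Cl2, rt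
Reagents that add atoms: none
Why: Noyori–Ikariya asymmetric transfer hydrogenation of an aryl alkyl ketone, in which the (R,R)-catalyst should deliver hydride to the face that gives the (R)-carbinol, as it does for acetophenone; acid-catalysed lactonisation is an acyl substitution that leaves the C–O bond of the stereocentre intact, and the meta-methoxy groups do not stabilise a benzylic cation.

Step 4
Reactants: 7 (R)-6-(3,5-dimethoxyphenyl)tetrahydro-2H-pyran-2-one
Product: 8 (R)-2-(3,5-dimethoxyphenyl)-6-methylenetetrahydro-2H-pyran
Conditions: Cp2TiMe2 (2 equiv), PhMe, 65 °C, dark; filtration through basic Al2O3 with Et3N-doped eluent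
Reagents that add atoms: dimethyltitanocene (Cp2TiMe2), C[Ti](C)(C1C=CC=C1)C1C=CC=C1
Why: Petasis methylenation; thermally formed Cp2Ti=CH2 adds to the lactone carbonyl and cycloreverts to the exocyclic enol ether under non-acidic, non-basic conditions that do not touch the benzylic stereocentre.

Step 5
Reactants: 9 diethyl malonate; 10 prenyl bromide (1-bromo-3-methylbut-2-ene)
Product: 11 diethyl 2-(3-methylbut-2-en-1-yl)malonate
Conditions: NaH, THF, 0 °C; then 10 (0.8 equiv), → rt
Reagents that add atoms: none
Why: malonic ester alkylation by SN2 displacement at the primary allylic bromide; an excess of malonate suppresses dialkylation.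

Step 6
Reactants: 11 diethyl 2-(3-methylbut-2-en-1-yl)malonate
Product: 12 2-(3-methylbut-2-en-1-yl)malonic acid
Conditions: KOH (2.5 equiv), EtOH/H2O, rt; cold aq. HCl to pH 2, extraction, concentration below 30 °C
Reagents that add atoms: potassium hydroxide, [K+].[OH-]
Why: ester saponification; cold, brief acidification and evaporation without heating avoid decarboxylation of the malonic acid and hydration of the prenyl alkene.

Step 7
Reactants: 12 2-(3-methylbut-2-en-1-yl)malonic acid
Product: 13 2-(3-methylbut-2-en-1-yl)malonyl dichloride
Conditions: (COCl)2 (2.5 equiv), DMF (cat.), CH2Cl2, 0 °C → rt; volatiles removed in vacuo, used at once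
Reagents that add atoms: oxalyl chloride, O=C(Cl)C(=O)Cl
Why: acid chloride formation through the chloroiminium (Vilsmeier-type) intermediate at or below room temperature, where unsaturated acid chlorides with trisubstituted alkenes are routinely made without HCl addition.

Step 8
Reactants: 8 (R)-2-(3,5-dimethoxyphenyl)-6-methylenetetrahydro-2H-pyran; 13 2-(3-methylbut-2-en-1-yl)malonyl dichloride
Product: 17 (R)-2-(3,5-dimethoxyphenyl)-6-(3-methylbut-2-en-1-yl)chromane-5,7-diol, via acid chloride enone 14 (not isolated), via acylketene 15 (not isolated), via dienone tautomer 16 (not isolated)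
Conditions: 2,6-di-tert-butylpyridine (2.2 equiv), CH2Cl2 (0.02 M), 13 (1.05 equiv) added slowly at −40 °C, → rt, then 40 °C; aq. NaHCO3
Reagents that add atoms: none
Why: Proposed new method: the electron-rich exocyclic CH2 of 8 (future C8) attacks one acyl chloride of 13, and loss of chloride and of a proton from the oxocarbenium ion gives the β-alkoxy enone 14, forming C7–C8. The remaining β-keto acid chloride loses HCl to acylketene 15, while pyridinium-mediated enolisation toward C4a turns the vinylogous ester into a 2-alkoxy dienol. C4a then adds to the ketene carbon C5 in a 6-exo-dig closure, which can equally be read as the 6π electrocyclisation of a dienylketene, to give dienone 16, and 16 enolises twice to arene 17. The closest known reactions are the Effenberger cyclisation, in which malonyl dichloride doubly C-acylates a ketone enol ether at both α-carbons to give a cyclic trione, and the dienylketene-to-phenol closure that ends the Danheiser benzannulation; new here are the 2-substituted malonyl dichloride, the lactone-derived exocyclic enol ether and the aromatising outcome. No stereocentre is created, since C4a and C6 of 16 are transient and vanish on enolisation, and C2 is never part of a reacting π system. Regiochemistry follows from connectivity: the malonyl central carbon can only end between the two new C–OH carbons (prenyl at C6), O1 is already alkylated and cannot close a pyranone, and the same product results if 8 first isomerises to its endocyclic isomer, because then C4a is acylated first and C8 second. The hindered base removes HCl without attacking the acid chloride, which protects the enol ether, the prenyl group and the benzylic ether, and slow addition at high dilution keeps 15 from being trapped by a second molecule of 8 or by the product phenols.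

## Compound list

1 | 1-bromo-3,5-dimethoxybenzene | COc1cc(Br)cc(OC)c1 | starting material
2 | glutaric anhydride | O=C1CCCC(=O)O1 | starting material
3 | 3,5-dimethoxyphenylmagnesium bromide | COc1cc([Mg]Br)cc(OC)c1 | intermediate
4 | 5-(3,5-dimethoxyphenyl)-5-oxopentanoic acid | COc1cc(OC)cc(C(=O)CCCC(=O)O)c1 | intermediate
5 | methyl 5-(3,5-dimethoxyphenyl)-5-oxopentanoate | COC(=O)CCCC(=O)c1cc(OC)cc(OC)c1 | intermediate
6 | methyl (R)-5-(3,5-dimethoxyphenyl)-5-hydroxypentanoate | COc1cc(OC)cc([C@H](O)CCCC(=O)OC)c1 | intermediate
7 | (R)-6-(3,5-dimethoxyphenyl)tetrahydro-2H-pyran-2-one | COc1cc(OC)cc([C@H]2CCCC(=O)O2)c1 | intermediate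
8 | (R)-2-(3,5-dimethoxyphenyl)-6-methylenetetrahydro-2H-pyran | COc1cc(OC)cc([C@H]2CCCC(=C)O2)c1 | intermediate
9 | diethyl malonate | CCOC(=O)CC(=O)OCC | starting material
10 | prenyl bromide (1-bromo-3-methylbut-2-ene) | CC(C)=CCBr | starting material
11 | diethyl 2-(3-methylbut-2-en-1-yl)malonate | CCOC(=O)C(CC=C(C)C)C(=O)OCC | intermediate
12 | 2-(3-methylbut-2-en-1-yl)malonic acid | CC(C)=CCC(C(=O)O)C(=O)O | intermediate
13 | 2-(3-methylbut-2-en-1-yl)malonyl dichloride | CC(C)=CCC(C(=O)Cl)C(=O)Cl | intermediate
14 | 2-{(E)-2-[(6R)-6-(3,5-dimethoxyphenyl)tetrahydro-2H-pyran-2-ylidene]acetyl}-5-methylhex-4-enoyl chloride (α-carbon of the acid chloride unassigned) | COc1cc(OC)cc([C@H]2CCC/C(=C\C(=O)C(CC=C(C)C)C(Cl)=O)O2)c1 | intermediate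
15 | 2-{(E)-2-[(6R)-6-(3,5-dimethoxyphenyl)tetrahydro-2H-pyran-2-ylidene]acetyl}-5-methylhexa-1,4-dien-1-one (acylketene) | COc1cc(OC)cc([C@H]2CCC/C(=C\C(=O)C(CC=C(C)C)=C=O)O2)c1 | intermediate
16 | (2R)-2-(3,5-dimethoxyphenyl)-6-(3-methylbut-2-en-1-yl)-2,3,4,4a-tetrahydro-5H-chromene-5,7(6H)-dione, the non-aromatic diketo tautomer of 17 with a C8=C8a double bond (C4a and C6 unassigned) | COc1cc(OC)cc([C@H]2CCC3C(=O)C(CC=C(C)C)C(=O)C=C3O2)c1 | intermediate
17 | (R)-2-(3,5-dimethoxyphenyl)-6-(3-methylbut-2-en-1-yl)chromane-5,7-diol | COc1cc(OC)cc([C@H]2CCc3c(cc(O)c(CC=C(C)C)c3O)O2)c1 | target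

## Step count and risk

Total step count: 8. Longest linear sequence: 5 steps (steps 1, 2, 3, 4 and 8); the dichloride branch has 3 steps (5, 6 and 7) before the convergent key step.

**Step 8 (key step, proposed new method).**
- What may go wrong: the second C–C bond may not form. After the first acylation, the acylketene can be intercepted between molecules, by hetero-cycloaddition with a second molecule of 8 or by O-acylation of product phenol. Enolisation toward C4a may also be too slow in the buffered medium, so that oligomers or hydrolysed keto acid result. Adventitious HCl could in addition ionise the benzylic O1–C2 bond and erode the stereocentre.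
- Fallback (known chemistry throughout): ring A is taken from phloroglucinol instead of being built, and the 6-prenyl regiochemistry is secured by symmetry. The fallback sets out from prenyl bromide 10, with commercial phloroglucinol and 3,5-dimethoxyacetophenone, and returns to the route at target 17.
- Phloroglucinol is monosilylated (i-Pr3SiCl, imidazole, DMF) to 5-(triisopropylsilyloxy)benzene-1,3-diol F1 and converted with MOMCl/i-Pr2NEt into [3,5-bis(methoxymethoxy)phenoxy]triisopropylsilane F2.
- Lithiation between the two MOM ethers (n-BuLi, THF, 0 °C), transmetalation with CuI and alkylation with 10 give [3,5-bis(methoxymethoxy)-4-(3-methylbut-2-en-1-yl)phenoxy]triisopropylsilane F3. Bu4NF then frees 3,5-bis(methoxymethoxy)-4-(3-methylbut-2-en-1-yl)phenol F4, in which both positions ortho to the hydroxyl are equivalent.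
- Ortho-formylation (MgCl2, Et3N, paraformaldehyde, MeCN) gives 2-hydroxy-4,6-bis(methoxymethoxy)-5-(3-methylbut-2-en-1-yl)benzaldehyde F5.
- Claisen–Schmidt condensation with 3,5-dimethoxyacetophenone (KOH, EtOH) gives (E)-1-(3,5-dimethoxyphenyl)-3-[2-hydroxy-4,6-bis(methoxymethoxy)-5-(3-methylbut-2-en-1-yl)phenyl]prop-2-en-1-one F6.
- Transfer hydrogenation with RuCl(p-cymene)[(S,S)-TsDPEN] and HCO2Na, which reduces the C=C bond of chalcones and then the carbonyl group, should give 2-[(3S)-3-(3,5-dimethoxyphenyl)-3-hydroxypropyl]-3,5-bis(methoxymethoxy)-4-(3-methylbut-2-en-1-yl)phenol F7.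
- Mitsunobu ring closure (PPh3, DIAD, THF) with inversion gives (R)-2-(3,5-dimethoxyphenyl)-5,7-bis(methoxymethoxy)-6-(3-methylbut-2-en-1-yl)chromane F8, and HCl in MeOH at 40 °C removes both MOM groups to give 17.

**Step 7.**
- What may go wrong: the HCl released can add across the prenyl double bond; the dichloride can lose HCl to a chlorocarbonylketene that dimerises; the malonic acid can decarboxylate if the mixture warms.
- Fallback: an HCl-free route through a silyl ester, setting out from diacid 12 and returning at dichloride 13. Treatment of 12 with hexamethyldisilazane gives bis(trimethylsilyl) 2-(3-methylbut-2-en-1-yl)malonate F9, which with (COCl)2 and catalytic DMF in CH2Cl2 at 0 °C gives 13 with Me3SiCl, CO and CO2 as the only co-products.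

**Step 4.**
- What may go wrong: acid-promoted isomerisation, hydration or hydrolysis of the enol ether while titanium residues are removed, and incomplete methylenation.
- Fallback: make the endocyclic isomer on purpose, setting out from lactone 7 and returning at target 17 through step 8. Addition of MeLi (1.05 equiv, THF, −78 °C) gives (6R)-6-(3,5-dimethoxyphenyl)-2-methyltetrahydro-2H-pyran-2-ol F10. Dehydration with (CF3CO)2O, Et3N and catalytic DMAP gives (R)-2-(3,5-dimethoxyphenyl)-6-methyl-3,4-dihydro-2H-pyran F11, which enters step 8 in place of 8; there C4a is acylated first and the methyl carbon (C8) closes the ring.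

**Step 1.**
- What may go wrong: a second addition of the Grignard reagent to the newly formed ketone, leading to the diaryl carbinol and its lactone, and loss of reagent by enolisation of the anhydride.
- Fallback: a ketone synthesis that cannot over-add, setting out from Grignard reagent 3 and returning at keto ester 5, so that step 2 is bypassed. Transmetalation of 3 with ZnBr2 gives 3,5-dimethoxyphenylzinc bromide F12, and Negishi acylation with commercial methyl 5-chloro-5-oxopentanoate under Pd(PPh3)4 catalysis (THF, 0 °C → rt) gives 5.

## Further compounds

F1 | step 8 | 5-(triisopropylsilyloxy)benzene-1,3-diol | CC(C)[Si](Oc1cc(O)cc(O)c1)(C(C)C)C(C)C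
F2 | step 8 | [3,5-bis(methoxymethoxy)phenoxy]triisopropylsilane | COCOc1cc(OCOC)cc(O[Si](C(C)C)(C(C)C)C(C)C)c1
F3 | step 8 | [3,5-bis(methoxymethoxy)-4-(3-methylbut-2-en-1-yl)phenoxy]triisopropylsilane | COCOc1cc(O[Si](C(C)C)(C(C)C)C(C)C)cc(OCOC)c1CC=C(C)C
F4 | step 8 | 3,5-bis(methoxymethoxy)-4-(3-methylbut-2-en-1-yl)phenol | COCOc1cc(O)cc(OCOC)c1CC=C(C)C
F5 | step 8 | 2-hydroxy-4,6-bis(methoxymethoxy)-5-(3-methylbut-2-en-1-yl)benzaldehyde | O=Cc1c(O)cc(OCOC)c(CC=C(C)C)c1OCOC
F6 | step 8 | (E)-1-(3,5-dimethoxyphenyl)-3-[2-hydroxy-4,6-bis(methoxymethoxy)-5-(3-methylbut-2-en-1-yl)phenyl]prop-2-en-1-one | COc1cc(OC)cc(C(=O)/C=C/c2c(O)cc(OCOC)c(CC=C(C)C)c2OCOC)c1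
F7 | step 8 | 2-[(3S)-3-(3,5-dimethoxyphenyl)-3-hydroxypropyl]-3,5-bis(methoxymethoxy)-4-(3-methylbut-2-en-1-yl)phenol | COc1cc(OC)cc([C@@H](O)CCc2c(O)cc(OCOC)c(CC=C(C)C)c2OCOC)c1
F8 | step 8 | (R)-2-(3,5-dimethoxyphenyl)-5,7-bis(methoxymethoxy)-6-(3-methylbut-2-en-1-yl)chromane | COc1cc(OC)cc([C@H]2CCc3c(cc(OCOC)c(CC=C(C)C)c3OCOC)O2)c1
F9 | step 7 | bis(trimethylsilyl) 2-(3-methylbut-2-en-1-yl)malonate | CC(C)=CCC(C(=O)O[Si](C)(C)C)C(=O)O[Si](C)(C)C
F10 | step 4 | (6R)-6-(3,5-dimethoxyphenyl)-2-methyltetrahydro-2H-pyran-2-ol (anomeric mixture) | COc1cc(OC)cc([C@H]2CCCC(C)(O)O2)c1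
F11 | step 4 | (R)-2-(3,5-dimethoxyphenyl)-6-methyl-3,4-dihydro-2H-pyran | COc1cc(OC)cc([C@H]2CCC=C(C)O2)c1
F12 | step 1 | 3,5-dimethoxyphenylzinc bromide | COc1cc([Zn]Br)cc(OC)c1
A1 | alternative 1 | (R)-2-(3,5-dimethoxyphenyl)-5,7-dihydroxy-6-(3-methylbut-2-en-1-yl)chroman-4-one | COc1cc(OC)cc([C@H]2CC(=O)c3c(cc(O)c(CC=C(C)C)c3O)O2)c1
A2 | alternative 1 | (2R)-2-(3,5-dimethoxyphenyl)-5-(phenylsulfinyl)-2,3-dihydro-4H-pyran-4-one (sulfur configuration open) | COc1cc(OC)cc([C@H]2CC(=O)C(S(=O)c3ccccc3)=CO2)c1
A3 | alternative 1 | 1-methoxy-2-(3-methylbut-2-en-1-yl)-1,3-bis(trimethylsilyloxy)buta-1,3-diene | C=C(O[Si](C)(C)C)C(CC=C(C)C)=C(OC)O[Si](C)(C)C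
A4 | alternative 2 | (R)-2-(3,5-dimethoxyphenyl)-5,7-bis(methoxymethoxy)-6-(3-methylbut-2-en-1-yl)-2H-chromene | COc1cc(OC)cc([C@H]2C=Cc3c(cc(OCOC)c(CC=C(C)C)c3OCOC)O2)c1
A5 | alternative 2 | (R)-1-[1-(3,5-dimethoxyphenyl)allyloxy]-3,5-bis(methoxymethoxy)-4-(3-methylbut-2-en-1-yl)-2-vinylbenzene | COc1cc(OC)cc([C@@H](C=C)Oc2cc(OCOC)c(CC=C(C)C)c(OCOC)c2C=C)c1
A6 | alternative 3 | (R)-2-(3,5-dimethoxyphenyl)-5,7-bis(methoxymethoxy)-6-(3-methylbut-2-en-1-yl)chromane | COc1cc(OC)cc([C@H]2CCc3c(cc(OCOC)c(CC=C(C)C)c3OCOC)O2)c1
A7 | alternative 3 | 2-(hydroxymethyl)-3,5-bis(methoxymethoxy)-4-(3-methylbut-2-en-1-yl)phenol | OCc1c(O)cc(OCOC)c(CC=C(C)C)c1OCOC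
A8 | alternative 3 | 3,5-dimethoxystyrene | C=Cc1cc(OC)cc(OC)c1
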